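The route rests on cutting the C5–C6 bond and the O–C6 bond of the epoxycyclohexane in one retrosynthetic stroke. The target offers a glycidic ester retron: its tetrasubstituted C5–C6 oxirane is fused to the six-membered ring, C6 carries the side-chain carbon C7 and sits beside the gem-dimethyl C1, and C5 bears a methyl group 1,3 to the C3 oxygen. An intramolecular Darzens condensation therefore closes the carbocycle and the oxirane in a single operation and sets C5 and C6 from C3. Its precursor is an open-chain tert-butyl 2-chloro ester with a gem-dimethyl group, one silyloxy stereocentre and a terminal methyl ketone, assembled from 3,3-dimethylglutaric anhydride by asymmetric methallylation.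

Key step: step 8

Remark: ring atoms are cited by carotenoid numbering (C1 gem-dimethyl carbon, C3 oxygenated carbon, C5 and C6 oxirane carbons, C7 the exocyclic carbon on C6), and TBS stands for tert-butyldimethylsilyl. The methallylborane of the (−)-α-pinene series is assumed to add to the Re face of aldehyde 4, as allyl- and methallyl-diisopinocampheylboranes of that series do with aliphatic aldehydes.

Step 1
Reactants: 1 3,3-dimethylglutaric anhydride
Product: 2 5-tert-butoxy-3,3-dimethyl-5-oxopentanoic acid
Conditions: KOtBu, THF, 0 °C → rt; then cold 1 M HCl to pH 3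
Reagents that add atoms: potassium tert-butoxide, CC(C)(C)[O-].[K+]
Why: Alkoxide opening of a symmetrical cyclic anhydride can give only one half ester, and the carboxylate that forms shields the second acyl group from further attack.

Step 2
Reactants: 2 5-tert-butoxy-3,3-dimethyl-5-oxopentanoic acid
Product: 3 tert-butyl 5-hydroxy-3,3-dimethylpentanoate
Conditions: BH3·SMe2, THF, 0 °C → rt; MeOH, then water
Reagents that add atoms: none
Why: Borane reduces a carboxylic acid through its acyloxyborane far faster than an ester, so the tert-butyl ester should survive, and its bulk should hold back lactonization of the hydroxy ester.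

Step 3
Reactants: 3 tert-butyl 5-hydroxy-3,3-dimethylpentanoate
Product: 4 tert-butyl 3,3-dimethyl-5-oxopentanoate
Conditions: TEMPO (cat.), PhI(OAc)2, CH2Cl2, rt
Reagents that add atoms: none
Why: Oxoammonium-mediated oxidation of a primary alcohol stops at the aldehyde in the absence of water and touches neither the ester nor the neopentyl framework.

Step 4
Reactants: 4 tert-butyl 3,3-dimethyl-5-oxopentanoate; 5 2-methylallylmagnesium chloride
Product: 7 tert-butyl (R)-5-hydroxy-3,3,7-trimethyloct-7-enoate, via B-methallyldiisopinocampheylborane 6 (not isolated)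
Conditions: (+)-B-methoxydiisopinocampheylborane [from (−)-α-pinene], 5, Et2O, −78 °C → rt; then 4, −78 °C; NaBO3·4H2O, THF/H2O, rt
Reagents that add atoms: 2-methylallylmagnesium chloride (5), CC(=C)C[Mg]Cl
Why: Asymmetric methallylboration of an aldehyde through a closed chair transition state, in which the isopinocampheyl groups direct the methallyl group to the Re face of 4 and set the (R) carbinol that becomes C3; the Grignard reagent is consumed in forming 6 before the ester-bearing aldehyde is added, and the perborate work-up is mild enough to avoid lactonization.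

Step 5
Reactants: 7 tert-butyl (R)-5-hydroxy-3,3,7-trimethyloct-7-enoate
Product: 8 tert-butyl (R)-5-(tert-butyldimethylsilyloxy)-3,3,7-trimethyloct-7-enoate
Conditions: TBSCl, imidazole, DMF, 0 °C → rt
Reagents that add atoms: tert-butyldimethylsilyl chloride, CC(C)(C)[Si](C)(C)Cl
Why: Routine silylation of an unhindered secondary alcohol, carried out directly after step 4, removes the hydroxyl that could lactonize and installs an ether that should withstand the amide base, alkoxide, hydride and ylide steps that follow.

Step 6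
Reactants: 8 tert-butyl (R)-5-(tert-butyldimethylsilyloxy)-3,3,7-trimethyloct-7-enoate
Product: 10 tert-butyl (2RS,5R)-5-(tert-butyldimethylsilyloxy)-2-chloro-3,3,7-trimethyloct-7-enoate, via lithium ester enolate 9 (not isolated)
Conditions: LiN(i-Pr)2, THF, −78 °C; then added to C2Cl6, THF, −78 → −40 °C
Reagents that add atoms: hexachloroethane, ClC(Cl)(Cl)C(Cl)(Cl)Cl
Why: Electrophilic chlorination of a lithium ester enolate, in which the ester α-methylene is the only acidic site, inverse addition to excess chlorine donor limits proton exchange with the product, the quaternary C3 excludes elimination, and the C2 configuration is immaterial because step 8 passes through the planar enolate.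

Step 7
Reactants: 10 tert-butyl (2RS,5R)-5-(tert-butyldimethylsilyloxy)-2-chloro-3,3,7-trimethyloct-7-enoate
Product: 12 tert-butyl (2RS,5S)-5-(tert-butyldimethylsilyloxy)-2-chloro-3,3-dimethyl-7-oxooctanoate, via secondary ozonide 11 (not isolated)
Conditions: O3, CH2Cl2, −78 °C; then PPh3, −78 °C → rt
Reagents that add atoms: ozone, [O-][O+]=O
Why: Ozonolysis with reductive work-up cleaves the only alkene, a 1,1-disubstituted one, to the methyl ketone while chloro ester and silyl ether are inert to ozone and phosphine (the C5 descriptor changes from R to S through the priority rules only).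

Step 8
Reactants: 12 tert-butyl (2RS,5S)-5-(tert-butyldimethylsilyloxy)-2-chloro-3,3-dimethyl-7-oxooctanoate
Product: 15 tert-butyl (1S,4S,6R)-4-(tert-butyldimethylsilyloxy)-2,2,6-trimethyl-7-oxabicyclo[4.1.0]heptane-1-carboxylate, via potassium chloro ester enolate 13 (not isolated), via potassium chlorohydrin alkoxide 14 (not isolated)
Conditions: KOtBu, THF/t-BuOH, −40 → 0 °C
Reagents that add atoms: none
Why: Intramolecular Darzens glycidic ester condensation: tert-butoxide deprotonates the chloro-bearing carbon (both C2 epimers of 12 give the same planar enolate 13), this future C6 adds reversibly to the ketone carbon (future C5), and the alkoxide 14 then displaces chloride from C6 with inversion. The closest known reaction type is the alkoxide-mediated Darzens condensation of α-chloro esters with enolizable ketones, including its ring-forming intramolecular variants. The cyclohexane closes by a 6-(enolexo)-exo-trig aldol addition assisted by the gem-dimethyl group, and the oxirane by a 3-exo-tet displacement that requires the C5 oxygen and the C6 chlorine to be trans-diaxial. C5 is controlled by the C3 stereocentre through a chair in which the axial C1 methyl keeps the C3 silyloxy group and the C5 methyl equatorial, so the C5 oxygen is axial and anti to the C3 oxygen, and C6 follows because the oxirane can only be cis-fused. The step needs chemoselective use of the chloro ester enolate and anti facial selectivity: aldolates that cannot reach the trans-diaxial arrangement return by retro-aldol, the tert-butyl ester blocks acyl attack by the ketone enolate, C6 has no β-hydrogen for loss of HCl, and the low temperature should hold back β-elimination of the silyloxy group.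

Step 9
Reactants: 15 tert-butyl (1S,4S,6R)-4-(tert-butyldimethylsilyloxy)-2,2,6-trimethyl-7-oxabicyclo[4.1.0]heptane-1-carboxylate
Product: 16 [(1R,4S,6R)-4-(tert-butyldimethylsilyloxy)-2,2,6-trimethyl-7-oxabicyclo[4.1.0]heptan-1-yl]methanol
Conditions: i-Bu2AlH (excess), CH2Cl2, −78 → 0 °C; aqueous potassium sodium tartrate
Reagents that add atoms: none
Why: Hydride reduction of a glycidic ester to the epoxy carbinol, in which the ester is the only reducible group, the tetrasubstituted oxirane offers hydride no accessible carbon, and the silyl ether is inert.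

Step 10
Reactants: 16 [(1R,4S,6R)-4-(tert-butyldimethylsilyloxy)-2,2,6-trimethyl-7-oxabicyclo[4.1.0]heptan-1-yl]methanol
Product: 17 (1S,4S,6R)-4-(tert-butyldimethylsilyloxy)-2,2,6-trimethyl-7-oxabicyclo[4.1.0]heptane-1-carbaldehyde
Conditions: (n-Pr)4N[RuO4] (cat.), N-methylmorpholine N-oxide, 4 Å molecular sieves, CH2Cl2, rt
Reagents that add atoms: none
Why: Ley–Griffith oxidation under neutral conditions spares the oxirane and the silyl ether, and the aldehyde formed has no α-hydrogen and so cannot enolize or epimerize.

Step 11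
Reactants: 17 (1S,4S,6R)-4-(tert-butyldimethylsilyloxy)-2,2,6-trimethyl-7-oxabicyclo[4.1.0]heptane-1-carbaldehyde; 18 1-(triphenylphosphoranylidene)propan-2-one
Product: 19 (E)-4-[(1S,4S,6R)-4-(tert-butyldimethylsilyloxy)-2,2,6-trimethyl-7-oxabicyclo[4.1.0]heptan-1-yl]but-3-en-2-one
Conditions: 18, toluene, 100 °C
Reagents that add atoms: 1-(triphenylphosphoranylidene)propan-2-one (18), CC(=O)C=P(c1ccccc1)(c1ccccc1)c1ccccc1
Why: Wittig olefination with a stabilized ylide should give the E enone under thermodynamic control, and the neutral, salt-free conditions suit a non-enolizable but hindered epoxy aldehyde that tolerates heating.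

Step 12
Reactants: 19 (E)-4-[(1S,4S,6R)-4-(tert-butyldimethylsilyloxy)-2,2,6-trimethyl-7-oxabicyclo[4.1.0]heptan-1-yl]but-3-en-2-one
Product: 20 (E)-4-[(1S,4S,6R)-4-hydroxy-2,2,6-trimethyl-7-oxabicyclo[4.1.0]heptan-1-yl]but-3-en-2-one
Conditions: n-Bu4NF, AcOH (1 equiv each), THF, 0 °C → rt
Reagents that add atoms: none
Why: Fluoride-driven desilylation buffered with acetic acid stays near neutrality, so neither acid-induced rearrangement of the vinyl oxirane nor base-induced enone chemistry should occur, and no stereocentre is touched, leaving the (3S,5R,6S) epoxy alcohol with its cis-fused oxirane.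

Step 13
Reactants: 20 (E)-4-[(1S,4S,6R)-4-hydroxy-2,2,6-trimethyl-7-oxabicyclo[4.1.0]heptan-1-yl]but-3-en-2-one; 21 tetradecanoyl chloride
Product: 22 (1R,3S,6S)-1,5,5-trimethyl-6-[(E)-3-oxobut-1-en-1-yl]-7-oxabicyclo[4.1.0]heptan-3-yl tetradecanoate
Conditions: 21, pyridine, DMAP (cat.), CH2Cl2, 0 °C → rt
Reagents that add atoms: tetradecanoyl chloride (21), CCCCCCCCCCCCCC(=O)Cl
Why: DMAP-catalysed acylation of the unhindered secondary alcohol through the acylpyridinium ion proceeds at oxygen with retention at C3 and leaves oxirane and enone alone.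

Compound list
1 | 3,3-dimethylglutaric anhydride | CC1(C)CC(=O)OC(=O)C1 | starting material
2 | 5-tert-butoxy-3,3-dimethyl-5-oxopentanoic acid | CC(C)(C)OC(=O)CC(C)(C)CC(=O)O | intermediate
3 | tert-butyl 5-hydroxy-3,3-dimethylpentanoate | CC(C)(C)OC(=O)CC(C)(C)CCO | intermediate
4 | tert-butyl 3,3-dimethyl-5-oxopentanoate | CC(C)(C)OC(=O)CC(C)(C)CC=O | intermediate
5 | 2-methylallylmagnesium chloride | CC(=C)C[Mg]Cl | starting material
6 | B-(2-methylallyl)diisopinocampheylborane of the (−)-α-pinene series | C=C(C)CB([C@H]1C[C@H]2C[C@@H]([C@@H]1C)C2(C)C)[C@H]1C[C@H]2C[C@@H]([C@@H]1C)C2(C)C | intermediate (not isolated)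
7 | tert-butyl (R)-5-hydroxy-3,3,7-trimethyloct-7-enoate | C=C(C)C[C@@H](O)CC(C)(C)CC(=O)OC(C)(C)C | intermediate
8 | tert-butyl (R)-5-(tert-butyldimethylsilyloxy)-3,3,7-trimethyloct-7-enoate | C=C(C)C[C@@H](O[Si](C)(C)C(C)(C)C)CC(C)(C)CC(=O)OC(C)(C)C | intermediate
9 | lithium enolate of ester 8 | C=C(C)C[C@@H](O[Si](C)(C)C(C)(C)C)CC(C)(C)C=C([O-])OC(C)(C)C.[Li+] | intermediate (not isolated)
10 | tert-butyl (2RS,5R)-5-(tert-butyldimethylsilyloxy)-2-chloro-3,3,7-trimethyloct-7-enoate | C=C(C)C[C@@H](O[Si](C)(C)C(C)(C)C)CC(C)(C)C(Cl)C(=O)OC(C)(C)C | intermediate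
11 | tert-butyl (5S)-5-(tert-butyldimethylsilyloxy)-2-chloro-3,3-dimethyl-6-(3-methyl-1,2,4-trioxolan-3-yl)hexanoate, isomer mixture | CC1(C[C@@H](O[Si](C)(C)C(C)(C)C)CC(C)(C)C(Cl)C(=O)OC(C)(C)C)OCOO1 | intermediate (not isolated)
12 | tert-butyl (2RS,5S)-5-(tert-butyldimethylsilyloxy)-2-chloro-3,3-dimethyl-7-oxooctanoate | CC(=O)C[C@@H](O[Si](C)(C)C(C)(C)C)CC(C)(C)C(Cl)C(=O)OC(C)(C)C | intermediate
13 | potassium enolate of chloro ester 12 | CC(=O)C[C@@H](O[Si](C)(C)C(C)(C)C)CC(C)(C)C(Cl)=C([O-])OC(C)(C)C.[K+] | intermediate (not isolated)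
14 | potassium alkoxide of tert-butyl (1R,2R,4S)-4-(tert-butyldimethylsilyloxy)-1-chloro-2-hydroxy-2,6,6-trimethylcyclohexane-1-carboxylate | CC(C)(C)[Si](C)(C)O[C@H]1CC(C)(C)[C@](Cl)(C(=O)OC(C)(C)C)[C@@]([O-])(C)C1.[K+] | intermediate (not isolated)
15 | tert-butyl (1S,4S,6R)-4-(tert-butyldimethylsilyloxy)-2,2,6-trimethyl-7-oxabicyclo[4.1.0]heptane-1-carboxylate | CC(C)(C)[Si](C)(C)O[C@H]1CC(C)(C)[C@]2(C(=O)OC(C)(C)C)O[C@]2(C)C1 | intermediate
16 | [(1R,4S,6R)-4-(tert-butyldimethylsilyloxy)-2,2,6-trimethyl-7-oxabicyclo[4.1.0]heptan-1-yl]methanol | CC(C)(C)[Si](C)(C)O[C@H]1CC(C)(C)[C@]2(CO)O[C@]2(C)C1 | intermediate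
17 | (1S,4S,6R)-4-(tert-butyldimethylsilyloxy)-2,2,6-trimethyl-7-oxabicyclo[4.1.0]heptane-1-carbaldehyde | CC(C)(C)[Si](C)(C)O[C@H]1CC(C)(C)[C@]2(C=O)O[C@]2(C)C1 | intermediate
18 | 1-(triphenylphosphoranylidene)propan-2-one | CC(=O)C=P(c1ccccc1)(c1ccccc1)c1ccccc1 | starting material
19 | (E)-4-[(1S,4S,6R)-4-(tert-butyldimethylsilyloxy)-2,2,6-trimethyl-7-oxabicyclo[4.1.0]heptan-1-yl]but-3-en-2-one | CC(C)(C)[Si](C)(C)O[C@H]1CC(C)(C)[C@]2(/C=C/C(C)=O)O[C@]2(C)C1 | intermediate
20 | (E)-4-[(1S,4S,6R)-4-hydroxy-2,2,6-trimethyl-7-oxabicyclo[4.1.0]heptan-1-yl]but-3-en-2-one, the (3S,5R,6S)-5,6-epoxy-3-hydroxy-5,6-dihydro-β-ionone | O[C@H]1CC(C)(C)[C@]2(/C=C/C(C)=O)O[C@]2(C)C1 | intermediate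
21 | tetradecanoyl chloride | CCCCCCCCCCCCCC(=O)Cl | starting material
22 | (1R,3S,6S)-1,5,5-trimethyl-6-[(E)-3-oxobut-1-en-1-yl]-7-oxabicyclo[4.1.0]heptan-3-yl tetradecanoate (CNP0118807.1) | CCCCCCCCCCCCCC(=O)O[C@H]1CC(C)(C)[C@]2(/C=C/C(C)=O)O[C@]2(C)C1 | target

Total step count: 13. Longest linear sequence: 13 steps (1 to 22); compounds 5, 18 and 21 are bought.

Steps most likely to fail

1. Step 8 (ring-forming Darzens condensation). The base may deprotonate the methyl ketone instead, leading to β-elimination of the silyloxy group. Bond formation between two fully substituted carbons beside the quaternary C1 may be slow, or the aldol closure may discriminate poorly between the two faces. The fallback sets out from 8 and comes back at 16, separating ring closure from oxirane formation and placing the oxygen by reagent control. Ester 8 would be reduced with i-Bu2AlH (CH2Cl2, −78 °C) to (R)-5-(tert-butyldimethylsilyloxy)-3,3,7-trimethyloct-7-enal F1. Ozonolysis of F1 (O3, CH2Cl2, −78 °C) through its ozonide F2 and reduction with PPh3 would give (S)-5-(tert-butyldimethylsilyloxy)-3,3-dimethyl-7-oxooctanal F3. An amine-salt-mediated intramolecular aldol condensation (dibenzylammonium trifluoroacetate, benzene, 50 °C), in which the aldehyde enamine attacks the ketone, would close the ring to (R)-4-(tert-butyldimethylsilyloxy)-2,6,6-trimethylcyclohex-1-ene-1-carbaldehyde F4. Reduction with NaBH4 and CeCl3·7H2O in MeOH at 0 °C would give [(R)-4-(tert-butyldimethylsilyloxy)-2,6,6-trimethylcyclohex-1-en-1-yl]methanol F5. A Sharpless asymmetric epoxidation (Ti(OiPr)4, D-(−)-diethyl tartrate, t-BuOOH, 4 Å molecular sieves, CH2Cl2, −20 °C) would then deliver oxygen to the face anti to the silyloxy group and give 16.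

2. Step 11 (Wittig olefination). The weakly nucleophilic stabilized ylide may add too slowly to an aldehyde flanked by two fully substituted carbons, and long heating may degrade the epoxy aldehyde. The fallback sets out from 17 and comes back at 19 by an aldol addition and elimination sequence. The lithium enolate of acetone (LiN(i-Pr)2, acetone, THF, −78 °C) would add to 17 to give 4-hydroxy-4-[(1R,4S,6R)-4-(tert-butyldimethylsilyloxy)-2,2,6-trimethyl-7-oxabicyclo[4.1.0]heptan-1-yl]butan-2-one F6 as a mixture of carbinol epimers. Mesylation (MeSO2Cl, Et3N, CH2Cl2, 0 °C) would give the methanesulfonate F7, which on addition of DBU in the same flask should eliminate by an E1cB pathway to the E enone 19.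

3. Step 6 (enolate chlorination). Proton exchange between the more acidic chloro ester and unreacted enolate may cause over-chlorination and return of starting ester, and enolization at the neopentyl α-carbon may be incomplete. The fallback sets out from 8 and comes back at 10 by halogenating a neutral, isolated enol derivative instead of quenching a basic enolate. The enolate of 8 would be trapped (LiN(i-Pr)2, Me3SiCl, THF, −78 °C) as the tert-butyl trimethylsilyl ketene acetal F8. After removal of the amine salts, F8 would be treated with N-chlorosuccinimide (CH2Cl2, 0 °C), which with no base present cannot cause proton exchange and should give 10.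

Further compounds
F1 | step 8 | (R)-5-(tert-butyldimethylsilyloxy)-3,3,7-trimethyloct-7-enal | C=C(C)C[C@@H](O[Si](C)(C)C(C)(C)C)CC(C)(C)CC=O
F2 | step 8 | (S)-5-(tert-butyldimethylsilyloxy)-3,3-dimethyl-6-(3-methyl-1,2,4-trioxolan-3-yl)hexanal, isomer mixture | CC1(C[C@@H](O[Si](C)(C)C(C)(C)C)CC(C)(C)CC=O)OCOO1
F3 | step 8 | (S)-5-(tert-butyldimethylsilyloxy)-3,3-dimethyl-7-oxooctanal | CC(=O)C[C@@H](O[Si](C)(C)C(C)(C)C)CC(C)(C)CC=O
F4 | step 8 | (R)-4-(tert-butyldimethylsilyloxy)-2,6,6-trimethylcyclohex-1-ene-1-carbaldehyde | CC(C)(C)[Si](C)(C)O[C@H]1CC(C)(C)C(C=O)=C(C)C1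
F5 | step 8 | [(R)-4-(tert-butyldimethylsilyloxy)-2,6,6-trimethylcyclohex-1-en-1-yl]methanol | CC(C)(C)[Si](C)(C)O[C@H]1CC(C)(C)C(CO)=C(C)C1
F6 | step 11 | 4-hydroxy-4-[(1R,4S,6R)-4-(tert-butyldimethylsilyloxy)-2,2,6-trimethyl-7-oxabicyclo[4.1.0]heptan-1-yl]butan-2-one, carbinol epimers | CC(C)(C)[Si](C)(C)O[C@H]1CC(C)(C)[C@]2(C(O)CC(C)=O)O[C@]2(C)C1
F7 | step 11 | methanesulfonate of F6 | CC(C)(C)[Si](C)(C)O[C@H]1CC(C)(C)[C@]2(C(OS(C)(=O)=O)CC(C)=O)O[C@]2(C)C1
F8 | step 6 | tert-butyl trimethylsilyl ketene acetal of 8 | C=C(C)C[C@@H](O[Si](C)(C)C(C)(C)C)CC(C)(C)C=C(O[Si](C)(C)C)OC(C)(C)C
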